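(Readings and results are calculated for an exercise.)

1. I began from a sum that stays constant: in the oak run, which is the flask itself followed to 30.0 h, the two substrates and two products always make up the charge. At that last reading the three measured columns gave 99.2 %, so I worked with the fraction left, not the fraction made.

| setting | oak | flask |
|---|---|---|
| left-handed substrate | 0.85 M | 0.85 M |
| right-handed substrate | 0.85 M | 0.85 M |
| partner | 2.55 M | 2.55 M |
| racemization catalyst | 5.4 mM | 5.4 mM |
| remark | the very flask that is asked about, followed so far |  |
| time |  | 4.0 d |

oak run (percent of the left-handed substrate and right-handed substrate together charged)

| time / h | left-handed substrate / % | right-handed substrate / % | left-handed product / % |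
|---|---|---|---|
| 1.50 | 44.8 | 48.7 | 6.8 |
| 4.00 | 40.4 | 43.6 | 15.5 |
| 8.00 | 37.1 | 39.0 | 24.0 |
| 12.0 | 33.8 | 35.6 | 29.4 |
| 20.0 | 32.0 | 31.8 | 35.4 |
| 25.0 | 29.9 | 31.8 | 38.5 |
| 30.0 | 30.1 | 30.2 | 38.9 |

(each reading ± 0.5 percentage points)

- partner is single-handed; left-handed substrate and right-handed substrate are mirror images of each other, charged as a racemate, each of them at the stated concentration
- steps thought possible: partner + left-handed substrate -> left-handed product; partner + right-handed substrate -> right-handed product; left-handed substrate + racemization catalyst <-> right-handed substrate + racemization catalyst; partner -> decomposed reagent
- an excess is the difference of the two amounts in percent of their sum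
- an excess is below zero if the other one leads
- the handed part of partner does not stay in what it makes, so the products of the two hands are mirror images too

- part of the left-handed substrate and right-handed substrate charged together that has reacted at 4.0 d
- excess of left-handed product over right-handed product in the product at 4.0 d
- excess of right-handed substrate over left-handed substrate among what is left of the two at 4.0 d

2. The substrate excess needed no sharp number: in the oak run the gap read 3.9 percentage points at 1.50 h and 0.1 points at 30.0 h, against a scatter of 0.5 points.

3. The right-handed product needed none either: the balance of the last oak reading left 0.8 points for it, a figure that carries the scatter, far less than the 38.9 % read for left-handed product.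

4. The fraction left did matter, since one minus it is the conversion. Its sum of two readings carries 0.71 points of scatter.

5. I named its negative logarithm the reach, and 0.506 read in the oak run at 30.0 h meant 39.7 % reacted. The substrate readings were still falling, so I expected slightly more by 4.0 d.

6. The forecast gave 42 % reacted, a product excess of 97 % and a substrate excess of 0 %, holding that “partner is decomposing”; its conversion stands above my 39.7 % at 30.0 h.

7. The flask gave 41.7 % reacted, a product excess of 98.7 % and a substrate excess of 0 %, so the forecast held. In the flask partner, the limiting reagent, fell to 39.8 % of its charge at 0.400 d and 1.29 % at 2.00 d, while left-handed product stood at 41.0 % at 2.00 d; right-handed product stood at 0.263 % at 4.00 d, and the relaxation half-life of the substrates by racemization alone was 0.808 h, short against 4.0 d. The reach of the flask at 4.0 d was 0.539; my 0.506 was a reading from the earlier time 30.0 h.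

    partner + left-handed substrate → left-handed product (k = 0.0406 M⁻¹ h⁻¹)
    partner + right-handed substrate → right-handed product (k = 2.44 × 10⁻⁴ M⁻¹ h⁻¹)
    left-handed substrate + racemization catalyst ⇌ right-handed substrate + racemization catalyst, rate k3*[racemization catalyst]*[left-handed substrate] forward; the back reaction follows from the equilibrium constant (k = 79.4 M⁻¹ h⁻¹)
    partner → decomposed reagent (k = 0.0679 h⁻¹)

8. For the neighbour charged with 0.64 M of partner, the other charges and the time held, I scaled the reach by the partner charge as an estimate, which gave 0.135, or 12.7 % reacted. That neighbour gave 12.1 % reacted.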